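Ring C is disconnected at C3–C4 and O1–C2, that is, at the salicyloyl unit of ring A, in which the C4 carbonyl carbon and O1 sit on the adjacent carbons C4a and C8a. Masking C4 as a 1,3-dithiane turns this unit into a carbon/oxygen 1,4-dinucleophile (acyl-anion carbon plus phenoxide). One double alkylation with (S)-4-phenyl-1,3,2-dioxathiolane 2,2-dioxide as chiral 1,2-dielectrophile supplies C3 and C2, closes ring C and sets C2 by SN2 inversion. The precursor is a 2-aryl-1,3-dithiane with one free phenol. The dithiane then protects C2 from retro-oxa-Michael racemisation while the pyranone is attached at C6; C8 prenylation and deprotection follow.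

Key step: step 4

Remark: the (S)-diol leads to the (2S)-flavanone because the single inversion at the benzylic carbon is offset by a change in CIP ranking (CH2O outranks phenyl in the sulfate; phenyl outranks C3 in the product).

Step 1
Reactants: 1 (S)-1-phenylethane-1,2-diol
Product: 3 (4S)-4-phenyl-1,3,2-dioxathiolane 2,2-dioxide, via cyclic sulfite 2 (not isolated)
Conditions: SOCl2, CH2Cl2, 0 °C to rt; then RuCl3·3H2O (1 mol %), NaIO4, MeCN/H2O, 0 °C
Reagents that add atoms: thionyl chloride, O=S(Cl)Cl; sodium periodate, [Na+].[O-]I(=O)(=O)=O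
Why: Cyclic sulfite formation followed by catalytic ruthenium tetroxide oxidation is the standard route to 1,2-cyclic sulfates and breaks no C–O bond, so the S configuration of the benzylic carbon should be retained.

Step 2
Reactants: 4 2,4,6-trihydroxybenzaldehyde
Product: 5 2-hydroxy-4,6-bis(methoxymethoxy)benzaldehyde
Conditions: MOMCl (2.2 equiv), i-Pr2NEt, CH2Cl2, 0 °C to rt
Reagents that add atoms: chloromethyl methyl ether, COCCl
Why: O-alkylation (acetal ether formation) should stop at the bis-ether because the remaining ortho hydroxyl is hydrogen-bonded to the formyl group and is the least nucleophilic; the two ortho hydroxyls are equivalent, so only one product can form.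

Step 3
Reactants: 5 2-hydroxy-4,6-bis(methoxymethoxy)benzaldehyde; 6 propane-1,3-dithiol
Product: 7 2-[2-hydroxy-4,6-bis(methoxymethoxy)phenyl]-1,3-dithiane
Conditions: LiBr (30 mol %), minimal MeCN, 75 °C
Reagents that add atoms: none
Why: Dithioacetalisation under essentially neutral Lewis-acid catalysis should convert the aldehyde into the Corey–Seebach acyl-anion precursor while the acid-labile MOM ethers survive.

Step 4
Reactants: 7 2-[2-hydroxy-4,6-bis(methoxymethoxy)phenyl]-1,3-dithiane; 3 (4S)-4-phenyl-1,3,2-dioxathiolane 2,2-dioxide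
Product: 10 (2S)-5,7-bis(methoxymethoxy)-2-phenylspiro[chromane-4,2'-[1,3]dithiane], via dilithio dianion 8 (not isolated), via benzylic lithium sulfate 9 (not isolated)
Conditions: n-BuLi (2.2 equiv), THF, −78 to −20 °C; 3 (1.1 equiv), −78 °C to rt; then DMPU, 55 °C
Reagents that add atoms: none
Why: Two-fold deprotonation of 7 gives the phenoxide/2-lithio-1,3-dithiane dianion 8, whose tertiary carbanion (the acyl-anion equivalent of C4) opens cyclic sulfate 3 by SN2 attack at the primary carbon, forming C3–C4 and leaving the benzylic carbon as sulfate monoester 9 with its configuration untouched; on warming, the ortho phenoxide displaces this sulfate at the benzylic carbon, forming O1–C2. The closest known reaction types are the one-pot double displacement of 1,2-cyclic sulfates by dinucleophiles (cyclopropanes from malonates, 1,4-benzodioxanes from catechols) and the opening of terminal epoxides by 2-aryl-2-lithio-1,3-dithianes. Ring C closes in a 6-exo-tet SN2 mode. C2 is the only new stereocentre (spiro C4 is not stereogenic) and is controlled by the S carbon of 3 through inversion, the descriptor remaining S because of the CIP ranking change. The step needs carbon-before-oxygen chemoselectivity and primary-carbon regioselectivity in the first alkylation, which the far higher nucleophilicity and the bulk of the dithianyl anion should secure. It also needs substitution rather than elimination or ionisation in the second alkylation, which is favoured by the intramolecular six-membered transition state and by the dithiane, since a non-enolisable C4 leaves no E1cB path to a chalcone.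

Step 5
Reactants: 11 pentan-3-one; 12 malonyl dichloride
Product: 13 6-ethyl-4-hydroxy-5-methyl-2H-pyran-2-one
Conditions: neat (11 in excess), rt to 50 °C
Reagents that add atoms: none
Why: C-acylation of the ketone enol followed by O-acylation of the new enol by the second acid chloride (4-hydroxy-2-pyranone synthesis from a ketone and malonyl dichloride) should give the 5-methyl-6-ethyl pyranone directly.

Step 6
Reactants: 13 6-ethyl-4-hydroxy-5-methyl-2H-pyran-2-one
Product: 14 3-bromo-6-ethyl-4-hydroxy-5-methyl-2H-pyran-2-one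
Conditions: NBS, CH2Cl2, 0 °C to rt
Reagents that add atoms: N-bromosuccinimide, O=C1CCC(=O)N1Br
Why: Electrophilic bromination should occur at C3, the only unsubstituted ring position and the nucleophilic carbon of the vinylogous acid.

Step 7
Reactants: 14 3-bromo-6-ethyl-4-hydroxy-5-methyl-2H-pyran-2-one
Product: 15 3-bromo-6-ethyl-4-(methoxymethoxy)-5-methyl-2H-pyran-2-one
Conditions: MOMCl, i-Pr2NEt, CH2Cl2, 0 °C
Reagents that add atoms: chloromethyl methyl ether, COCCl
Why: O-alkylation of the acidic 4-hydroxyl with a hard electrophile should give the 4-alkoxy-2-pyranone, masking the acidic proton for the organozinc coupling.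

Step 8
Reactants: 10 (2S)-5,7-bis(methoxymethoxy)-2-phenylspiro[chromane-4,2'-[1,3]dithiane]; 15 3-bromo-6-ethyl-4-(methoxymethoxy)-5-methyl-2H-pyran-2-one
Product: 18 6-ethyl-4-(methoxymethoxy)-5-methyl-3-[(2S)-5,7-bis(methoxymethoxy)-2-phenylspiro[chromane-4,2'-[1,3]dithian]-6-yl]-2H-pyran-2-one, via aryllithium 16 (not isolated), via arylzinc chloride 17 (not isolated)
Conditions: n-BuLi (1.2 equiv), THF, 0 °C; ZnCl2 (1.3 equiv), 0 °C to rt; 15, Pd2(dba)3 (2.5 mol %), RuPhos (10 mol %), THF, 65 °C
Reagents that add atoms: none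
Why: Directed ortho-metalation should occur at C6, the position flanked by both MOM ethers, and transmetalation to zinc followed by Negishi coupling with the 3-bromopyranone forms the hindered aryl–pyranone bond; C2 is a simple benzylic ether here (C4 masked) and should be configurationally inert.

Step 9
Reactants: 18 6-ethyl-4-(methoxymethoxy)-5-methyl-3-[(2S)-5,7-bis(methoxymethoxy)-2-phenylspiro[chromane-4,2'-[1,3]dithian]-6-yl]-2H-pyran-2-one
Product: 19 (2S)-6-[6-ethyl-4-(methoxymethoxy)-5-methyl-2-oxo-2H-pyran-3-yl]-5,7-bis(methoxymethoxy)-2-phenylchroman-4-one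
Conditions: MeI (10 equiv), CaCO3, MeCN/H2O (9:1), 45 °C
Reagents that add atoms: water, O
Why: Alkylative hydrolysis of the dithiane (S-methylation, thionium ion, hydration) should unmask the C4 ketone under buffered, non-oxidising conditions that spare the electron-rich ring, the MOM groups and C2.

Step 10
Reactants: 19 (2S)-6-[6-ethyl-4-(methoxymethoxy)-5-methyl-2-oxo-2H-pyran-3-yl]-5,7-bis(methoxymethoxy)-2-phenylchroman-4-one
Product: 20 (2S)-6-[6-ethyl-4-(methoxymethoxy)-5-methyl-2-oxo-2H-pyran-3-yl]-8-iodo-5,7-bis(methoxymethoxy)-2-phenylchroman-4-one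
Conditions: NIS, CF3CO2H (10 mol %), MeCN, 0 °C to rt
Reagents that add atoms: N-iodosuccinimide, O=C1CCC(=O)N1I
Why: Electrophilic aromatic iodination should occur at C8, the only unsubstituted position of ring A (activated by O1 and the C7 ether), under base-free conditions that do not endanger C2.

Step 11
Reactants: 20 (2S)-6-[6-ethyl-4-(methoxymethoxy)-5-methyl-2-oxo-2H-pyran-3-yl]-8-iodo-5,7-bis(methoxymethoxy)-2-phenylchroman-4-one; 21 tributyl(3-methylbut-2-en-1-yl)stannane
Product: 22 (2S)-6-[6-ethyl-4-(methoxymethoxy)-5-methyl-2-oxo-2H-pyran-3-yl]-5,7-bis(methoxymethoxy)-8-(3-methylbut-2-en-1-yl)-2-phenylchroman-4-one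
Conditions: Pd2(dba)3 (5 mol %), P(2-furyl)3 (20 mol %), DMF, 80 °C
Reagents that add atoms: none
Why: Stille coupling should transfer the prenyl group through its α-carbon (linear isomer) under neutral conditions, so the flavanone stereocentre, which is sensitive to base through retro-oxa-Michael opening, is not exposed to base.

Step 12
Reactants: 22 (2S)-6-[6-ethyl-4-(methoxymethoxy)-5-methyl-2-oxo-2H-pyran-3-yl]-5,7-bis(methoxymethoxy)-8-(3-methylbut-2-en-1-yl)-2-phenylchroman-4-one
Product: 23 (2S)-6-(6-ethyl-4-hydroxy-5-methyl-2-oxo-2H-pyran-3-yl)-5,7-dihydroxy-8-(3-methylbut-2-en-1-yl)-2-phenylchroman-4-one (CNP0482269.1)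
Conditions: 3 M HCl (aq)/MeOH (1:4), 45 °C
Reagents that add atoms: none
Why: Acid-catalysed acetal exchange with methanol should remove the two aryl MOM ethers and the pyranone MOM ether as dimethoxymethane; flavanones are configurationally stable to dilute acid and the prenyl group should survive a short exposure.

Compound list
1 | (S)-1-phenylethane-1,2-diol | OC[C@@H](O)c1ccccc1 | starting material
2 | (4S)-4-phenyl-1,3,2-dioxathiolane 2-oxide (cyclic sulfite, both sulfur epimers) | O=S1OC[C@H](c2ccccc2)O1 | intermediate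
3 | (4S)-4-phenyl-1,3,2-dioxathiolane 2,2-dioxide | O=S1(=O)OC[C@H](c2ccccc2)O1 | intermediate
4 | 2,4,6-trihydroxybenzaldehyde | O=Cc1c(O)cc(O)cc1O | starting material
5 | 2-hydroxy-4,6-bis(methoxymethoxy)benzaldehyde | O=Cc1c(O)cc(OCOC)cc1OCOC | intermediate
6 | propane-1,3-dithiol | SCCCS | starting material
7 | 2-[2-hydroxy-4,6-bis(methoxymethoxy)phenyl]-1,3-dithiane | Oc1cc(OCOC)cc(OCOC)c1C1SCCCS1 | intermediate
8 | lithium 2-(2-lithio-1,3-dithian-2-yl)-3,5-bis(methoxymethoxy)phenoxide (dianion of 7) | [Li]Oc1cc(OCOC)cc(OCOC)c1C1([Li])SCCCS1 | intermediate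
9 | dilithium salt of (1R)-2-{2-[2-hydroxy-4,6-bis(methoxymethoxy)phenyl]-1,3-dithian-2-yl}-1-phenylethyl hydrogen sulfate | [Li]Oc1cc(OCOC)cc(OCOC)c1C1(C[C@H](c2ccccc2)OS(=O)(=O)O[Li])SCCCS1 | intermediate
10 | (2S)-5,7-bis(methoxymethoxy)-2-phenylspiro[chromane-4,2'-[1,3]dithiane] | COCOc1cc2c(c(OCOC)c1)C1(C[C@@H](c3ccccc3)O2)SCCCS1 | intermediate
11 | pentan-3-one | CCC(=O)CC | starting material
12 | malonyl dichloride | O=C(Cl)CC(=O)Cl | starting material
13 | 6-ethyl-4-hydroxy-5-methyl-2H-pyran-2-one | CCc1oc(=O)cc(O)c1C | intermediate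
14 | 3-bromo-6-ethyl-4-hydroxy-5-methyl-2H-pyran-2-one | CCc1oc(=O)c(Br)c(O)c1C | intermediate
15 | 3-bromo-6-ethyl-4-(methoxymethoxy)-5-methyl-2H-pyran-2-one | CCc1oc(=O)c(Br)c(OCOC)c1C | intermediate
16 | (2S)-6-lithio-5,7-bis(methoxymethoxy)-2-phenylspiro[chromane-4,2'-[1,3]dithiane] | COCOc1cc2c(c(OCOC)c1[Li])C1(C[C@@H](c3ccccc3)O2)SCCCS1 | intermediate
17 | (2S)-6-(chlorozincio)-5,7-bis(methoxymethoxy)-2-phenylspiro[chromane-4,2'-[1,3]dithiane] | COCOc1cc2c(c(OCOC)c1[Zn]Cl)C1(C[C@@H](c3ccccc3)O2)SCCCS1 | intermediate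
18 | 6-ethyl-4-(methoxymethoxy)-5-methyl-3-[(2S)-5,7-bis(methoxymethoxy)-2-phenylspiro[chromane-4,2'-[1,3]dithian]-6-yl]-2H-pyran-2-one | CCc1oc(=O)c(-c2c(OCOC)cc3c(c2OCOC)C2(C[C@@H](c4ccccc4)O3)SCCCS2)c(OCOC)c1C | intermediate
19 | (2S)-6-[6-ethyl-4-(methoxymethoxy)-5-methyl-2-oxo-2H-pyran-3-yl]-5,7-bis(methoxymethoxy)-2-phenylchroman-4-one | CCc1oc(=O)c(-c2c(OCOC)cc3c(c2OCOC)C(=O)C[C@@H](c2ccccc2)O3)c(OCOC)c1C | intermediate
20 | (2S)-6-[6-ethyl-4-(methoxymethoxy)-5-methyl-2-oxo-2H-pyran-3-yl]-8-iodo-5,7-bis(methoxymethoxy)-2-phenylchroman-4-one | CCc1oc(=O)c(-c2c(OCOC)c(I)c3c(c2OCOC)C(=O)C[C@@H](c2ccccc2)O3)c(OCOC)c1C | intermediate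
21 | tributyl(3-methylbut-2-en-1-yl)stannane | CCCC[Sn](CCCC)(CCCC)CC=C(C)C | starting material
22 | (2S)-6-[6-ethyl-4-(methoxymethoxy)-5-methyl-2-oxo-2H-pyran-3-yl]-5,7-bis(methoxymethoxy)-8-(3-methylbut-2-en-1-yl)-2-phenylchroman-4-one | CCc1oc(=O)c(-c2c(OCOC)c(CC=C(C)C)c3c(c2OCOC)C(=O)C[C@@H](c2ccccc2)O3)c(OCOC)c1C | intermediate
23 | (2S)-6-(6-ethyl-4-hydroxy-5-methyl-2-oxo-2H-pyran-3-yl)-5,7-dihydroxy-8-(3-methylbut-2-en-1-yl)-2-phenylchroman-4-one | CCc1oc(=O)c(-c2c(O)c(CC=C(C)C)c3c(c2O)C(=O)C[C@@H](c2ccccc2)O3)c(O)c1C | target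

Total step count: 12. Longest linear sequence: 8 (steps 2, 3, 4, 8, 9, 10, 11, 12, from 2,4,6-trihydroxybenzaldehyde).

Steps most likely to fail

Step 4. The carbanion may attack the benzylic instead of the primary carbon of the cyclic sulfate (wrong ring connectivity). The benzylic sulfate may also ionise or eliminate before the phenoxide closes the ring, with loss of configurational purity or formation of a styrene. Fallback, setting out from 7 and returning at 10: dianion 8 is generated as in the route and treated with commercial (S)-2-phenyloxirane. Opening at the terminal carbon, the established regiochemistry for 2-aryl-2-lithio-1,3-dithianes, should give after aqueous quench (1R)-2-{2-[2-hydroxy-4,6-bis(methoxymethoxy)phenyl]-1,3-dithian-2-yl}-1-phenylethan-1-ol F1. Intramolecular Mitsunobu etherification (PPh3, diisopropyl azodicarboxylate, toluene, 0 °C to rt) then closes ring C with inversion to give 10. The two bonds are then made in two separately controlled operations, and the leaving group is generated only at the carbinol carbon.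

Step 8. Metalation may occur at C8 or at the benzylic C2–H instead of C6. Slow reductive elimination in the doubly ortho-substituted coupling may lead to protodemetalation. Fallback, setting out from 10 and returning at 22, with both substituents introduced by electrophilic iodination and base-free Stille coupling:
- The dithiane is removed as in step 9 to give (2S)-5,7-bis(methoxymethoxy)-2-phenylchroman-4-one F2.
- Iodination (NIS, catalytic CF3CO2H, MeCN) of this 5,7-dialkoxyflavanone is expected at C8 and should give (2S)-8-iodo-5,7-bis(methoxymethoxy)-2-phenylchroman-4-one F3.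
- Stille coupling with 21 should give (2S)-5,7-bis(methoxymethoxy)-8-(3-methylbut-2-en-1-yl)-2-phenylchroman-4-one F4.
- A second iodination at C6, the only free position left, should give (2S)-6-iodo-5,7-bis(methoxymethoxy)-8-(3-methylbut-2-en-1-yl)-2-phenylchroman-4-one F5.
- Bromide 15 is converted with hexabutylditin (Pd(PPh3)4, toluene, 110 °C) into 6-ethyl-4-(methoxymethoxy)-5-methyl-3-(tributylstannyl)-2H-pyran-2-one F6.
- Stille coupling of F5 with F6 (Pd2(dba)3, AsPh3, CuI, DMF, 70 °C) returns to 22.

Step 11. Transmetalation of the bulky prenylstannane at the doubly flanked iodide may be slow, leading to reductive loss of iodine, and allylic transposition may give the 1,1-dimethylallyl isomer. Fallback, setting out from 20 and returning at 22: Stille coupling with allyltributylstannane, which transmetalates faster and has no transposition issue, should give (2S)-8-allyl-6-[6-ethyl-4-(methoxymethoxy)-5-methyl-2-oxo-2H-pyran-3-yl]-5,7-bis(methoxymethoxy)-2-phenylchroman-4-one F7. Olefin cross-metathesis with excess 2-methylbut-2-ene (second-generation Grubbs catalyst, CH2Cl2, 40 °C) then converts the allyl into the prenyl group of 22 under neutral conditions.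

Further compounds
F1 | step 4 | (1R)-2-{2-[2-hydroxy-4,6-bis(methoxymethoxy)phenyl]-1,3-dithian-2-yl}-1-phenylethan-1-ol | Oc1cc(OCOC)cc(OCOC)c1C1(C[C@@H](O)c2ccccc2)SCCCS1
F2 | step 8 | (2S)-5,7-bis(methoxymethoxy)-2-phenylchroman-4-one | COCOc1cc2c(c(OCOC)c1)C(=O)C[C@@H](c1ccccc1)O2
F3 | step 8 | (2S)-8-iodo-5,7-bis(methoxymethoxy)-2-phenylchroman-4-one | COCOc1c(I)c2c(c(OCOC)c1)C(=O)C[C@@H](c1ccccc1)O2
F4 | step 8 | (2S)-5,7-bis(methoxymethoxy)-8-(3-methylbut-2-en-1-yl)-2-phenylchroman-4-one | COCOc1c(CC=C(C)C)c2c(c(OCOC)c1)C(=O)C[C@@H](c1ccccc1)O2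
F5 | step 8 | (2S)-6-iodo-5,7-bis(methoxymethoxy)-8-(3-methylbut-2-en-1-yl)-2-phenylchroman-4-one | COCOc1c(CC=C(C)C)c2c(c(OCOC)c1I)C(=O)C[C@@H](c1ccccc1)O2
F6 | step 8 | 6-ethyl-4-(methoxymethoxy)-5-methyl-3-(tributylstannyl)-2H-pyran-2-one | CCCC[Sn](CCCC)(CCCC)c1c(OCOC)c(C)c(CC)oc1=O
F7 | step 11 | (2S)-8-allyl-6-[6-ethyl-4-(methoxymethoxy)-5-methyl-2-oxo-2H-pyran-3-yl]-5,7-bis(methoxymethoxy)-2-phenylchroman-4-one | CCc1oc(=O)c(-c2c(OCOC)c(CC=C)c3c(c2OCOC)C(=O)C[C@@H](c2ccccc2)O3)c(OCOC)c1C
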